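**Retrosynthetic overview**

1. Feature: in the chromanone C ring (O1–C2–C3–C4–C4a–C8a) the only stereocentre, C3 (B-ring aryl and H), sits next to the C4 carbonyl. C3 and C4 together are the flat trisubstituted C3=C4 alkene of a 3-aryl-2H-chromene, and the C4–H can carry configuration to C3 by a 1,2-shift while C4 becomes C=O.
2. Target 17 ⇐ diacetate 16 ⇐ pinacol rearrangement (H shift C4→C3) of cis-diol 15 ⇐ ligand-controlled osmylation of isoflav-3-ene 13.
3. 13 ⇐ 3-arylcoumarin 10 (lactone reduction, Mitsunobu closure of the 2H-pyran, acetylation) ⇐ Perkin condensation of arylacetic acid 8 with 2,4,6-trihydroxybenzaldehyde 9.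
4. 8 ⇐ angular chromene aldehyde 4 (O-methylation, one-carbon homologation through the nitrile) ⇐ 2,4-dihydroxybenzaldehyde 1 + 3-methylbut-2-enal 2.
5. Ring order: dimethylpyran on the B ring (step 1), A-ring-fused pyranone (step 5), reopened and reclosed as the 2H-pyran C ring (steps 6–7); no ring closes afterwards.

Key step: step 9

Remark: the stereocentre of the target is read as (3R) (priorities C4(=O) > C2 > aryl > H). The dihydroquinine ligand series in step 9 is chosen on that basis, from the usual face mnemonic.

**Route**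

Step 1
Reactants: 1 2,4-dihydroxybenzaldehyde; 2 3-methylbut-2-enal
Product: 4 5-hydroxy-2,2-dimethyl-2H-chromene-6-carbaldehyde, via o-quinone methide 3 (not isolated)
Conditions: pyridine, 120 °C (sealed), 16 h
Reagents that add atoms: none
Why: Knoevenagel-type condensation of the enal at C3 of the resorcinol ring (between the two hydroxyls) should give o-quinone methide 3, which closes by oxa-6π electrocyclisation onto the 4-oxygen because the 2-hydroxyl stays hydrogen-bonded to the formyl group, so the angular 5-hydroxy-6-formyl chromene is expected.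

Step 2
Reactants: 4 5-hydroxy-2,2-dimethyl-2H-chromene-6-carbaldehyde
Product: 5 5-methoxy-2,2-dimethyl-2H-chromene-6-carbaldehyde
Conditions: MeI, K2CO3, DMF, 40 °C
Reagents that add atoms: iodomethane CI
Why: Williamson O-methylation of the only acidic site, with the polar solvent breaking the hydrogen bond to the aldehyde.

Step 3
Reactants: 5 5-methoxy-2,2-dimethyl-2H-chromene-6-carbaldehyde
Product: 7 2-(5-methoxy-2,2-dimethyl-2H-chromen-6-yl)acetonitrile, via N-(1-tosylvinyl)formamide 6 (not isolated)
Conditions: TosMIC, t-BuOK (2.5 equiv), DME, −50 °C; then MeOH, reflux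
Reagents that add atoms: p-toluenesulfonylmethyl isocyanide Cc1ccc(cc1)S(=O)(=O)C[N+]#[C-]
Why: van Leusen reductive cyanation, in which the TosMIC anion adds to the aldehyde, the oxazoline opens to formamide 6, and methanolysis of the formyl group with loss of sulfinate gives the homologated nitrile; low temperature and excess base should suppress oxazole formation.

Step 4
Reactants: 7 2-(5-methoxy-2,2-dimethyl-2H-chromen-6-yl)acetonitrile
Product: 8 2-(5-methoxy-2,2-dimethyl-2H-chromen-6-yl)acetic acid
Conditions: KOH, EtOH/H2O, reflux; then 1 M HCl, 0 °C, to pH 3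
Reagents that add atoms: potassium hydroxide [K+].[OH-]; water O
Why: base hydrolysis of a nitrile through the amide, to which the chromene and the aryl ether are inert; the brief cold acidification spares the acid-sensitive pyran alkene.

Step 5
Reactants: 8 2-(5-methoxy-2,2-dimethyl-2H-chromen-6-yl)acetic acid; 9 2,4,6-trihydroxybenzaldehyde
Product: 10 3-(5-methoxy-2,2-dimethyl-2H-chromen-6-yl)-2-oxo-2H-chromene-5,7-diyl diacetate
Conditions: Ac2O, Et3N, 110 °C
Reagents that add atoms: acetic anhydride CC(=O)OC(C)=O
Why: Perkin–Oglialoro condensation, in which the enolised mixed anhydride of 8 condenses with the aldehyde and lactonises onto an ortho oxygen; the two ortho oxygens are equivalent, so one coumarin is expected, and the remaining phenols emerge as acetates.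

Step 6
Reactants: 10 3-(5-methoxy-2,2-dimethyl-2H-chromen-6-yl)-2-oxo-2H-chromene-5,7-diyl diacetate
Product: 11 2-[(Z)-3-hydroxy-2-(5-methoxy-2,2-dimethyl-2H-chromen-6-yl)prop-1-enyl]benzene-1,3,5-triol
Conditions: DIBAL-H (8 equiv), CH2Cl2/THF, −78 → 0 °C; Rochelle salt, under Ar
Reagents that add atoms: none
Why: DIBAL-H 1,2-reduction of the unsaturated lactone through the lactol to the allylic alcohol, with reductive removal of both aryl acetates; the Z geometry is inherited from the ring, and the air-sensitive product is carried on crude.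

Step 7
Reactants: 11 2-[(Z)-3-hydroxy-2-(5-methoxy-2,2-dimethyl-2H-chromen-6-yl)prop-1-enyl]benzene-1,3,5-triol
Product: 12 3-(5-methoxy-2,2-dimethyl-2H-chromen-6-yl)-2H-chromene-5,7-diol
Conditions: PPh3, DIAD (slow addition), THF, 0 °C
Reagents that add atoms: none
Why: intramolecular Mitsunobu etherification (6-exo-tet SN2 at the primary allylic carbon) by an ortho phenol; the two ortho hydroxyls are equivalent and the para hydroxyl cannot reach, so a single 2H-chromene should form.

Step 8
Reactants: 12 3-(5-methoxy-2,2-dimethyl-2H-chromen-6-yl)-2H-chromene-5,7-diol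
Product: 13 3-(5-methoxy-2,2-dimethyl-2H-chromen-6-yl)-2H-chromene-5,7-diyl diacetate
Conditions: Ac2O, pyridine, DMAP (cat.), CH2Cl2, 0 °C → rt
Reagents that add atoms: acetic anhydride CC(=O)OC(C)=O
Why: pyridine-mediated O-acetylation of both phenols, which stabilises the isoflavene and makes the A ring electron-poor for steps 9 and 10.

Step 9
Reactants: 13 3-(5-methoxy-2,2-dimethyl-2H-chromen-6-yl)-2H-chromene-5,7-diyl diacetate
Product: 15 (3R,4S)-cis-3,4-dihydroxy-3-(5-methoxy-2,2-dimethyl-2H-chromen-6-yl)chromane-5,7-diyl diacetate, via cyclic osmate(VI) ester 14 (not isolated)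
Conditions: OsO4 (1.0 equiv), (DHQ)2PHAL (1.1 equiv), CH2Cl2, −78 °C; then aq. NaHSO3, THF, rt
Reagents that add atoms: osmium tetroxide O=[Os](=O)(=O)=O
Why: The ligand-bound OsO4 should add across C3=C4 in a suprafacial [3+2] cycloaddition to give osmate ester 14, which bisulfite cleaves reductively to the cis-diol; the closest known reaction is the Sharpless asymmetric dihydroxylation of 1-arylcycloalkenes, run here in its stoichiometric low-temperature form as established for isoflav-3-enes. No ring of the target closes; only the transient five-membered osmate ring forms. Both stereocentres are set by the ligand: with the B-ring aryl in the south-west and H-4 in the south-east quadrant of the mnemonic, the dihydroquinine ligand delivers both oxygens to the α face, which corresponds to (3R,4S), and suprafacial addition makes the diol cis. The step needs chemoselectivity for the trisubstituted C3=C4 alkene over the cis-disubstituted pyran alkene of the B-ring unit; this is secured by the higher reactivity of the more substituted stilbene-like alkene, by the ligand pocket (which accelerates aryl-substituted trisubstituted alkenes but not cis-alkenes), by the adjacent gem-dimethyl group and by using one equivalent of oxidant. The acetates should survive because the osmylation is anhydrous and base-free and the osmate cleavage is run below pH 7.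

Step 10
Reactants: 15 (3R,4S)-cis-3,4-dihydroxy-3-(5-methoxy-2,2-dimethyl-2H-chromen-6-yl)chromane-5,7-diyl diacetate
Product: 16 (3R)-3-(5-methoxy-2,2-dimethyl-2H-chromen-6-yl)-4-oxochromane-5,7-diyl diacetate
Conditions: BF3·OEt2 (0.2 equiv), CH2Cl2, −40 → −10 °C; cold aq. NaHCO3 quench
Reagents that add atoms: none
Why: pinacol (semipinacol) rearrangement in which the Lewis acid ionises the tertiary C3–OH (benzylic to the 2-methoxy-4-alkoxyaryl ring, while the acetylated A ring disfavours ionisation at C4) and the pseudoaxial C4–H, anti to the leaving group, shifts suprafacially to C3 as C4 becomes the ketone; the hydrogen arrives on the face it occupied at C4, so the (4S) centre should dictate (3R).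

Step 11
Reactants: 16 (3R)-3-(5-methoxy-2,2-dimethyl-2H-chromen-6-yl)-4-oxochromane-5,7-diyl diacetate
Product: 17 (3R)-5,7-dihydroxy-3-(5-methoxy-2,2-dimethyl-2H-chromen-6-yl)chroman-4-one
Conditions: NH4OAc (8 equiv), MeOH/H2O 4:1, rt; work-up at pH ≤ 7
Reagents that add atoms: none
Why: ammonium acetate-mediated neutral methanolysis of aryl acetates, which should free both phenols without the base that would enolise the C3–H next to the ketone.

**Compound list**

1 | 2,4-dihydroxybenzaldehyde | O=Cc1ccc(O)cc1O | starting material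
2 | 3-methylbut-2-enal | CC(C)=CC=O | starting material
3 | 2-hydroxy-3-(3-methylbut-2-enylidene)-4-oxocyclohexa-1,5-diene-1-carbaldehyde (o-quinone methide) | O=CC1=C(O)C(=CC=C(C)C)C(=O)C=C1 | intermediate (not isolated)
4 | 5-hydroxy-2,2-dimethyl-2H-chromene-6-carbaldehyde | O=Cc1ccc2OC(C)(C)C=Cc2c1O | intermediate
5 | 5-methoxy-2,2-dimethyl-2H-chromene-6-carbaldehyde | COc1c(C=O)ccc2c1C=CC(C)(C)O2 | intermediate
6 | N-[2-(5-methoxy-2,2-dimethyl-2H-chromen-6-yl)-1-tosylethenyl]formamide (alkene geometry undefined) | O=CNC(=Cc1ccc2c(c1OC)C=CC(C)(C)O2)S(=O)(=O)c1ccc(C)cc1 | intermediate (not isolated)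
7 | 2-(5-methoxy-2,2-dimethyl-2H-chromen-6-yl)acetonitrile | COc1c(CC#N)ccc2c1C=CC(C)(C)O2 | intermediate
8 | 2-(5-methoxy-2,2-dimethyl-2H-chromen-6-yl)acetic acid | COc1c(CC(=O)O)ccc2c1C=CC(C)(C)O2 | intermediate
9 | 2,4,6-trihydroxybenzaldehyde | O=Cc1c(O)cc(O)cc1O | starting material
10 | 3-(5-methoxy-2,2-dimethyl-2H-chromen-6-yl)-2-oxo-2H-chromene-5,7-diyl diacetate | COc1c(C2=Cc3c(OC(C)=O)cc(OC(C)=O)cc3OC2=O)ccc2c1C=CC(C)(C)O2 | intermediate
11 | 2-[(Z)-3-hydroxy-2-(5-methoxy-2,2-dimethyl-2H-chromen-6-yl)prop-1-enyl]benzene-1,3,5-triol | COc1c(/C(CO)=C/c2c(O)cc(O)cc2O)ccc2c1C=CC(C)(C)O2 | intermediate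
12 | 3-(5-methoxy-2,2-dimethyl-2H-chromen-6-yl)-2H-chromene-5,7-diol | COc1c(C2=Cc3c(O)cc(O)cc3OC2)ccc2c1C=CC(C)(C)O2 | intermediate
13 | 3-(5-methoxy-2,2-dimethyl-2H-chromen-6-yl)-2H-chromene-5,7-diyl diacetate | COc1c(C2=Cc3c(OC(C)=O)cc(OC(C)=O)cc3OC2)ccc2c1C=CC(C)(C)O2 | intermediate
14 | cyclic osmate(VI) ester bridging O3 and O4 of 15 (ligand omitted) | COc1c([C@@]2(O[Os]3(=O)=O)COc4cc(OC(C)=O)cc(OC(C)=O)c4[C@@H]2O3)ccc2c1C=CC(C)(C)O2 | intermediate (not isolated)
15 | (3R,4S)-cis-3,4-dihydroxy-3-(5-methoxy-2,2-dimethyl-2H-chromen-6-yl)chromane-5,7-diyl diacetate | COc1c([C@@]2(O)COc3cc(OC(C)=O)cc(OC(C)=O)c3[C@@H]2O)ccc2c1C=CC(C)(C)O2 | intermediate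
16 | (3R)-3-(5-methoxy-2,2-dimethyl-2H-chromen-6-yl)-4-oxochromane-5,7-diyl diacetate | COc1c([C@@H]2COc3cc(OC(C)=O)cc(OC(C)=O)c3C2=O)ccc2c1C=CC(C)(C)O2 | intermediate
17 | (3R)-5,7-dihydroxy-3-(5-methoxy-2,2-dimethyl-2H-chromen-6-yl)chroman-4-one | COc1c([C@@H]2COc3cc(O)cc(O)c3C2=O)ccc2c1C=CC(C)(C)O2 | target

**Step count and risks**

Total steps: 11. Longest linear sequence: 11 steps (1 → 17); 2 and 9 are commercial partners.

Steps most likely to fail:

1. Step 9. The osmium reagent may also attack the pyran C=C of the B-ring unit, or face discrimination may be weak because the ortho-methoxy aryl group is twisted out of the alkene plane. The fallback sets out from 13 and comes back at 16, fixing C3 by a dynamic kinetic resolution instead of by alkene face selection. Dimethyldioxirane (1.0 equiv, acetone, −40 °C), an oxidant that favours the more substituted alkene, should give the racemic cis-fused 3,4-epoxide F1. A trace of BF3·OEt2 (Meinwald rearrangement with the same hydride shift) should convert it into the racemic ketone F2. Asymmetric transfer hydrogenation under dynamic kinetic resolution (RuCl[(R,R)-TsDPEN](p-cymene), HCO2H/Et3N, EtOAc, rt), with C3 epimerising through the enol, should give the cis-(3R,4R)-alcohol F3. Dess–Martin periodinane with NaHCO3 in CH2Cl2 at 0 °C then returns 16.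

2. Step 10. The C3 cation may lose a proton (to the achiral enol or to a chromene) instead of accepting the C4 hydride, or the acid may enolise 16 or attack the pyran alkene; each erodes the C3 configuration or the material. The fallback sets out from 15 and comes back at 16, replacing free-acid ionisation by a cyclic-orthoester pinacol rearrangement. Trimethyl orthoformate with catalytic PPTS in CH2Cl2 should give the cyclic orthoformate F4 (epimers at the orthoester carbon). BF3·OEt2 or TMSOTf at −78 °C should generate the dioxolanylium ion, which opens at the tertiary benzylic C3–O with synchronous anti hydride shift and releases the ketone 16 with formate as the leaving group, under aprotic conditions.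

3. Step 6. Once the acetates are stripped, the lactone carries electron-releasing aluminium phenoxides and its reduction may stall or turn to conjugate reduction, and the free phloroglucinol-type allylic alcohol may oxidise or oligomerise on handling. The fallback sets out from 10 and comes back at 12, masking the phenols as silyl ethers through the reduction and ring closure. NH4OAc in aqueous MeOH should give the 5,7-dihydroxycoumarin F5, and TBSCl/imidazole in DMF the bis-silyl ether F6. DIBAL-H (3 equiv, CH2Cl2, −78 → 0 °C) should then give the (Z)-allylic alcohol phenol F7, and PPh3/DIAD the bis-silyl isoflav-3-ene F8. TBAF buffered with AcOH in THF at 0 °C frees 12, which is acetylated at once as in step 8.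

**Further compounds**

F1 | step 9 | rac-cis-3,4-epoxy-3-(5-methoxy-2,2-dimethyl-2H-chromen-6-yl)chromane-5,7-diyl diacetate | COc1c(C23COc4cc(OC(C)=O)cc(OC(C)=O)c4C2O3)ccc2c1C=CC(C)(C)O2
F2 | step 9 | rac-3-(5-methoxy-2,2-dimethyl-2H-chromen-6-yl)-4-oxochromane-5,7-diyl diacetate | COc1c(C2COc3cc(OC(C)=O)cc(OC(C)=O)c3C2=O)ccc2c1C=CC(C)(C)O2
F3 | step 9 | (3R,4R)-cis-4-hydroxy-3-(5-methoxy-2,2-dimethyl-2H-chromen-6-yl)chromane-5,7-diyl diacetate | COc1c([C@@H]2COc3cc(OC(C)=O)cc(OC(C)=O)c3[C@@H]2O)ccc2c1C=CC(C)(C)O2
F4 | step 10 | cyclic methyl orthoformate (2-methoxy-1,3-dioxolane) of diol 15, epimers at the orthoester carbon | COc1c([C@@]23COc4cc(OC(C)=O)cc(OC(C)=O)c4[C@@H]2OC(OC)O3)ccc2c1C=CC(C)(C)O2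
F5 | step 6 | 5,7-dihydroxy-3-(5-methoxy-2,2-dimethyl-2H-chromen-6-yl)-2H-chromen-2-one | COc1c(C2=Cc3c(O)cc(O)cc3OC2=O)ccc2c1C=CC(C)(C)O2
F6 | step 6 | 5,7-bis(tert-butyldimethylsilyloxy)-3-(5-methoxy-2,2-dimethyl-2H-chromen-6-yl)-2H-chromen-2-one | COc1c(C2=Cc3c(O[Si](C)(C)C(C)(C)C)cc(O[Si](C)(C)C(C)(C)C)cc3OC2=O)ccc2c1C=CC(C)(C)O2
F7 | step 6 | 3,5-bis(tert-butyldimethylsilyloxy)-2-[(Z)-3-hydroxy-2-(5-methoxy-2,2-dimethyl-2H-chromen-6-yl)prop-1-enyl]phenol | COc1c(/C(CO)=C/c2c(O)cc(O[Si](C)(C)C(C)(C)C)cc2O[Si](C)(C)C(C)(C)C)ccc2c1C=CC(C)(C)O2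
F8 | step 6 | 5,7-bis(tert-butyldimethylsilyloxy)-3-(5-methoxy-2,2-dimethyl-2H-chromen-6-yl)-2H-chromene | COc1c(C2=Cc3c(O[Si](C)(C)C(C)(C)C)cc(O[Si](C)(C)C(C)(C)C)cc3OC2)ccc2c1C=CC(C)(C)O2
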